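Decide now to watch the starting material, not the target, and to reckon each flask by its margin.

| setting | spring | dawn | ochre | green | amber |
|---|---|---|---|---|---|
| starting material | 0.010 M | 0.010 M | 0.010 M | 0.010 M | 0.010 M |
| partner | 0.012 M | 0.051 M | 0.0420 M | 0.0110 M | 0.0210 M |
| remark | run made earlier | run made earlier |  |  |  |
| time |  |  | 25 min | 25 min | 25 min |

| run | time / min | starting material / % | target / % |
|---|---|---|---|
| spring | 4.00 | 52.3 | 10.6 |
| spring | 8.00 | 35.8 | 23.6 |
| spring | 12.0 | 26.7 | 31.6 |
| spring | 15.0 | 22.5 | 35.3 |
| spring | 20.0 | 16.0 | 38.2 |
| spring | 25.0 | 13.1 | 40.0 |
| dawn | 2.00 | 21.4 | 11.4 |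
| dawn | 3.00 | 12.4 | 18.9 |
| dawn | 6.00 | 2.6 | 36.8 |
| dawn | 10.0 | 0.8 | 46.6 |
| dawn | 15.0 | 0 | 49.4 |
| dawn | 25.0 | 0 | 46.2 |

(scatter of a reading: 0.5 percentage points)

- what was read earlier has a scatter of 0.5 percentage points, one standard deviation

- part of the starting material that has reacted at the end, ochre
- part of the starting material that has reacted at the end, green
- part of the starting material that has reacted at the end, amber
- what raising the concentration of partner from its lowest to its highest value here does to the part of the starting material that has reacted (changes below 5 percentage points count as none) (it falls / no change / it rises)

Work in fractions of the starting material's charge, and assume that one partner goes with each starting material. Then partner minus starting material stays put, so freeze it: this difference is the margin, 0.100 for green. Spring's margin is 0.200, and with it the 13.1 % left at 25.0 min gives a pace, the rate constant times the charge, of 0.149 min⁻¹. Dawn, a different run, gives 0.154 min⁻¹ from its 3.00 min reading.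

Now build green. Take the main step first and hold partner at its charge, the pseudo-first-order picture: 1.67 % is left. Add the loss of partner through the frozen margin, and 16.8 % is left, a change of 15 percentage points.

Then add the rest. Spring at 4.00 min has 10.6 % of target, while 47.7 % of the starting material is gone, and dawn's target slides from 49.4 % to 46.2 %. Read these as steps beyond the loss of starting material, which is what the question counts. They may still bend the pace: spring's first reading gives 0.177 min⁻¹, which puts green at 86.0 % reacted. Commit to 83.2 % for green and 99.1 % for amber, with ochre practically complete.

The forecast gives 100 % for ochre, 83 % for green and 98.8 % for amber, with the trend it rises, and says of its slight drift in the rate constant: “target arises late and later decays in dawn, but this matters little”.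

The flasks give >99.9 % for ochre, 84.0 % for green and 99.2 % for amber, and across them it rises, by 16 points.

    starting material + partner → intermediate + released group (k = 0.269 M⁻¹ s⁻¹)
    intermediate ⇌ target (K = 1.88, k = 0.00256 s⁻¹)
    intermediate ⇌ isomer of the product (K = 3.00, k = 8.13 × 10⁻⁴ s⁻¹)
    starting material + released group ⇌ idle adduct, settled at all times (K = 56.0 M⁻¹)
    released group → by-product carried off (k = 0.00671 s⁻¹)

Ochre reaches >99.9 % against green's 84.0 %, mainly because of the difference in partner charge. Within green, two things act together, its falling partner and the early reading: with the level held it reaches 98.5 %, and read at 250 min it reaches 99.8 %. At 25 min green's partner stands at 0.262 of the starting material's charge and the starting material at 16.0 %, a gap of 0.102, still the margin. For green read at 1.0 h, margin and pace leave 5.92 %, and that run shows 5.42 %.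

(The runs were computed from invented constants; the scatter is artificial.)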